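**Retrosynthetic overview**
- Target 20 comes from tribenzyl flavonol 19 by hydrogenolysis; 19 comes from flavone 17 by hydroxylation at C3 (epoxidation of C2=C3, acid opening).
- The strategy rests on ring C: the carbonyl carbon C4 lies between C4a of ring A and the C3=C2–aryl unit, and O1 sits on C8a. C4 is therefore taken from carbon monoxide, C2–C3 from a terminal arylalkyne, and C4a/O1 from a 2-iodophenol; one palladium-catalysed carbonylative annulation forms C4a–C4, C4–C3 and O1–C2.
- Ring A partner 8 comes from 3-hydroxy-4,5-dimethoxybenzaldehyde 1 (MOM ether, Baeyer–Villiger, benzyl ether, directed lithiation/iodination, MOM removal).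
- Ring B partner 13 comes from 3,5-dihydroxy-4-methoxybenzoic acid 9 (perbenzylation, reduction, oxidation, Ohira–Bestmann homologation).
- Rings A and B are bought as benzenes; ring C is the only ring formed, in step 10.

Key step: step 10

Remark: compounds 1, 9 and carbon monoxide are taken as purchasable. The target has no stereocentre; epoxide 18 is racemic and both of its stereocentres are lost within the same step.

**Route**

Step 1
Reactants: 1 3-hydroxy-4,5-dimethoxybenzaldehyde
Product: 2 3,4-dimethoxy-5-(methoxymethoxy)benzaldehyde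
Conditions: MOMCl, i-Pr2NEt, CH2Cl2, 0 °C to rt
Reagents that add atoms: chloromethyl methyl ether (MOMCl), COCCl
Why: Williamson-type O-alkylation of the phenol with the reactive α-chloro ether installs the MOM acetal, which later serves as the ortho-directing group, and leaves the aldehyde untouched.

Step 2
Reactants: 2 3,4-dimethoxy-5-(methoxymethoxy)benzaldehyde
Product: 4 3,4-dimethoxy-5-(methoxymethoxy)phenol, via aryl formate 3 (not isolated)
Conditions: mCPBA, CH2Cl2, 0 °C to rt; aq. NaHCO3 wash; then K2CO3 (cat.), MeOH, rt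
Reagents that add atoms: meta-chloroperoxybenzoic acid (mCPBA), O=C(OO)c1cccc(Cl)c1
Why: Baeyer–Villiger oxidation in the Dakin sense, in which the electron-rich trioxygenated aryl group migrates in the Criegee adduct to give formate 3, which mild methanolysis cleaves to the phenol while the MOM acetal survives.

Step 3
Reactants: 4 3,4-dimethoxy-5-(methoxymethoxy)phenol
Product: 5 5-(benzyloxy)-1,2-dimethoxy-3-(methoxymethoxy)benzene
Conditions: BnBr, K2CO3, DMF, rt
Reagents that add atoms: benzyl bromide, BrCc1ccccc1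
Why: Williamson ether synthesis on the potassium phenoxide; benzyl is chosen so that this ether falls at the end together with the ring B benzyl ethers.

Step 4
Reactants: 5 5-(benzyloxy)-1,2-dimethoxy-3-(methoxymethoxy)benzene
Product: 7 1-(benzyloxy)-2-iodo-4,5-dimethoxy-3-(methoxymethoxy)benzene, via aryllithium 6 (not isolated)
Conditions: n-BuLi, TMEDA, THF, −20 to 0 °C; then I2, THF, −78 °C to rt
Reagents that add atoms: iodine, II
Why: Directed ortho-metalation, in which the hydrogen between OMOM and OBn is flanked by the strongly coordinating acetal and a second ether oxygen, whereas the other ring hydrogen lies between OBn and the weakly directing OMe, so lithiation should occur at the former and iodine then traps aryllithium 6.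

Step 5
Reactants: 7 1-(benzyloxy)-2-iodo-4,5-dimethoxy-3-(methoxymethoxy)benzene
Product: 8 3-(benzyloxy)-2-iodo-5,6-dimethoxyphenol
Conditions: HCl (cat.), MeOH, 40 °C
Reagents that add atoms: none
Why: Acid-catalysed acetal exchange removes the MOM group as dimethoxymethane, while the benzyl ether, the methyl ethers and the aryl iodide are stable to dilute methanolic HCl.

Step 6
Reactants: 9 3,5-dihydroxy-4-methoxybenzoic acid
Product: 10 benzyl 3,5-bis(benzyloxy)-4-methoxybenzoate
Conditions: BnBr (3.5 equiv), K2CO3, DMF, 60 °C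
Reagents that add atoms: benzyl bromide, BrCc1ccccc1
Why: Exhaustive Williamson and carboxylate alkylation benzylates both phenols and the acid in one operation.

Step 7
Reactants: 10 benzyl 3,5-bis(benzyloxy)-4-methoxybenzoate
Product: 11 [3,5-bis(benzyloxy)-4-methoxyphenyl]methanol
Conditions: LiAlH4, THF, 0 °C to rt
Reagents that add atoms: none
Why: Hydride reduction of the ester by LiAlH4 gives the benzylic alcohol; aryl benzyl and methyl ethers are inert.

Step 8
Reactants: 11 [3,5-bis(benzyloxy)-4-methoxyphenyl]methanol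
Product: 12 3,5-bis(benzyloxy)-4-methoxybenzaldehyde
Conditions: Dess–Martin periodinane, CH2Cl2, rt
Reagents that add atoms: none
Why: Dess–Martin oxidation of the primary benzylic alcohol stops at the aldehyde under neutral conditions.

Step 9
Reactants: 12 3,5-bis(benzyloxy)-4-methoxybenzaldehyde
Product: 13 1,3-bis(benzyloxy)-5-ethynyl-2-methoxybenzene
Conditions: dimethyl (1-diazo-2-oxopropyl)phosphonate, K2CO3, MeOH, rt
Reagents that add atoms: dimethyl (1-diazo-2-oxopropyl)phosphonate (Ohira–Bestmann reagent), COP(=O)(OC)C(=[N+]=[N-])C(C)=O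
Why: Ohira–Bestmann variant of the Seyferth–Gilbert homologation, in which methoxide deacylates the reagent, the diazomethylphosphonate anion adds to the aldehyde, and loss of dimethyl phosphate and N2 with 1,2-hydrogen shift gives the terminal alkyne without touching the benzyl ethers.

Step 10
Reactants: 8 3-(benzyloxy)-2-iodo-5,6-dimethoxyphenol; 13 1,3-bis(benzyloxy)-5-ethynyl-2-methoxybenzene; 14 carbon monoxide
Product: 17 5-(benzyloxy)-2-[3,5-bis(benzyloxy)-4-methoxyphenyl]-7,8-dimethoxy-4H-chromen-4-one, via ynone 15 (not isolated), via enaminone 16 (not isolated)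
Conditions: CO (20 bar), PdCl2(PPh3)2 (5 mol %), Et2NH (solvent), 120 °C, autoclave, no copper salt
Reagents that add atoms: none
Why: Zerovalent palladium, formed from the divalent palladium precatalyst PdCl2(PPh3)2 under CO and amine, inserts into the C4a–I bond of 8, CO insertion gives the aroylpalladium species, and amine-assisted transfer of the alkynyl group of 13 followed by reductive elimination gives ynone 15 (bonds C4a–C4 and C4–C3). Diethylamine adds to 15 in conjugate fashion to give enaminone 16, and the phenol oxygen then attacks C2 and expels the amine, so ring C is closed by a 6-endo addition–elimination (bond O1–C2); no stereocentre is formed. The closest known reaction type is the palladium-catalysed carbonylative annulation of 2-iodophenols with terminal alkynes to flavones. The step needs carbonylative over direct coupling, which is favoured by the two ortho oxygen substituents on the aryl palladium (slow alkynyl transfer, fast CO insertion), by the CO pressure, and by leaving out copper, since a copper acetylide would speed the CO-free coupling that ends in a 2-arylbenzofuran. It also needs 6-endo over 5-exo (aurone) closure, which passage through enaminone 16 secures because the amine-bearing C2 is then the electrophilic site. The ring A substitution pattern is fixed by the position of the iodine alone, with no acylation of the electron-rich ring.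

Step 11
Reactants: 17 5-(benzyloxy)-2-[3,5-bis(benzyloxy)-4-methoxyphenyl]-7,8-dimethoxy-4H-chromen-4-one
Product: 19 5-(benzyloxy)-2-[3,5-bis(benzyloxy)-4-methoxyphenyl]-3-hydroxy-7,8-dimethoxy-4H-chromen-4-one, via 2,3-epoxide 18 (not isolated)
Conditions: dimethyldioxirane (excess, acetone solution), CH2Cl2, 0 °C to rt; evaporate; then p-TsOH (cat.), CH2Cl2, rt
Reagents that add atoms: dimethyldioxirane, CC1(C)OO1
Why: Electrophilic oxygen transfer from the dioxirane to the C2=C3 bond gives racemic epoxide 18, and acid-catalysed opening at C2 (cation stabilised by O1 and the aryl ring) with loss of H3 gives the 3-hydroxyflavone, so both transient stereocentres vanish; this is the known dioxirane route from flavones to flavonols, helped here by the 5-benzyloxy group, which cannot hydrogen-bond to the C4 carbonyl.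

Step 12
Reactants: 19 5-(benzyloxy)-2-[3,5-bis(benzyloxy)-4-methoxyphenyl]-3-hydroxy-7,8-dimethoxy-4H-chromen-4-one
Product: 20 3,5-dihydroxy-2-(3,5-dihydroxy-4-methoxyphenyl)-7,8-dimethoxy-4H-chromen-4-one
Conditions: H2 (1 atm), Pd/C (10 %), EtOAc/MeOH, rt
Reagents that add atoms: none
Why: Catalytic hydrogenolysis cleaves the three benzylic C–O bonds and should leave the methyl ethers and the fully substituted, conjugated C2=C3 bond of the flavonol intact.

**Compound list**

1 | 3-hydroxy-4,5-dimethoxybenzaldehyde | COc1cc(C=O)cc(O)c1OC | starting material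
2 | 3,4-dimethoxy-5-(methoxymethoxy)benzaldehyde | COCOc1cc(C=O)cc(OC)c1OC | intermediate
3 | 3,4-dimethoxy-5-(methoxymethoxy)phenyl formate (not isolated) | COCOc1cc(OC=O)cc(OC)c1OC | intermediate
4 | 3,4-dimethoxy-5-(methoxymethoxy)phenol | COCOc1cc(O)cc(OC)c1OC | intermediate
5 | 5-(benzyloxy)-1,2-dimethoxy-3-(methoxymethoxy)benzene | COCOc1cc(OCc2ccccc2)cc(OC)c1OC | intermediate
6 | [6-(benzyloxy)-3,4-dimethoxy-2-(methoxymethoxy)phenyl]lithium (not isolated) | COCOc1c([Li])c(OCc2ccccc2)cc(OC)c1OC | intermediate
7 | 1-(benzyloxy)-2-iodo-4,5-dimethoxy-3-(methoxymethoxy)benzene | COCOc1c(I)c(OCc2ccccc2)cc(OC)c1OC | intermediate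
8 | 3-(benzyloxy)-2-iodo-5,6-dimethoxyphenol | COc1cc(OCc2ccccc2)c(I)c(O)c1OC | intermediate
9 | 3,5-dihydroxy-4-methoxybenzoic acid | COc1c(O)cc(C(=O)O)cc1O | starting material
10 | benzyl 3,5-bis(benzyloxy)-4-methoxybenzoate | COc1c(OCc2ccccc2)cc(C(=O)OCc2ccccc2)cc1OCc1ccccc1 | intermediate
11 | [3,5-bis(benzyloxy)-4-methoxyphenyl]methanol | COc1c(OCc2ccccc2)cc(CO)cc1OCc1ccccc1 | intermediate
12 | 3,5-bis(benzyloxy)-4-methoxybenzaldehyde | COc1c(OCc2ccccc2)cc(C=O)cc1OCc1ccccc1 | intermediate
13 | 1,3-bis(benzyloxy)-5-ethynyl-2-methoxybenzene | C#Cc1cc(OCc2ccccc2)c(OC)c(OCc2ccccc2)c1 | intermediate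
14 | carbon monoxide | [C-]#[O+] | starting material
15 | 1-[6-(benzyloxy)-2-hydroxy-3,4-dimethoxyphenyl]-3-[3,5-bis(benzyloxy)-4-methoxyphenyl]prop-2-yn-1-one (not isolated) | COc1cc(OCc2ccccc2)c(C(=O)C#Cc2cc(OCc3ccccc3)c(OC)c(OCc3ccccc3)c2)c(O)c1OC | intermediate
16 | 1-[6-(benzyloxy)-2-hydroxy-3,4-dimethoxyphenyl]-3-[3,5-bis(benzyloxy)-4-methoxyphenyl]-3-(diethylamino)prop-2-en-1-one (not isolated; geometry of the push–pull double bond not fixed) | COc1cc(OCc2ccccc2)c(C(=O)C=C(N(CC)CC)c2cc(OCc3ccccc3)c(OC)c(OCc3ccccc3)c2)c(O)c1OC | intermediate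
17 | 5-(benzyloxy)-2-[3,5-bis(benzyloxy)-4-methoxyphenyl]-7,8-dimethoxy-4H-chromen-4-one | COc1cc(OCc2ccccc2)c2c(=O)cc(-c3cc(OCc4ccccc4)c(OC)c(OCc4ccccc4)c3)oc2c1OC | intermediate
18 | 5-(benzyloxy)-2-[3,5-bis(benzyloxy)-4-methoxyphenyl]-2,3-epoxy-7,8-dimethoxy-2,3-dihydro-4H-chromen-4-one (not isolated; racemic, one enantiomer drawn, oxirane cis-fused to ring C) | O=C1[C@H]2O[C@@]2(c2cc(OCc3ccccc3)c(OC)c(OCc3ccccc3)c2)Oc2c(OC)c(OC)cc(OCc3ccccc3)c21 | intermediate
19 | 5-(benzyloxy)-2-[3,5-bis(benzyloxy)-4-methoxyphenyl]-3-hydroxy-7,8-dimethoxy-4H-chromen-4-one | COc1cc(OCc2ccccc2)c2c(=O)c(O)c(-c3cc(OCc4ccccc4)c(OC)c(OCc4ccccc4)c3)oc2c1OC | intermediate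
20 | 3,5-dihydroxy-2-(3,5-dihydroxy-4-methoxyphenyl)-7,8-dimethoxy-4H-chromen-4-one | COc1cc(O)c2c(=O)c(O)c(-c3cc(O)c(OC)c(O)c3)oc2c1OC | target

**Step count and risks**

Total step count: 12. Longest linear sequence: 8 steps (steps 1–5, then 10–12); the ring B branch (steps 6–9) has 4 steps.

Steps most likely to fail:

1. Step 10 (key step). Oxidative addition into the electron-rich, doubly ortho-substituted C–I bond may stall. Alkynyl transfer may overtake CO insertion, giving CO-free coupling and then benzofuran formation. The aroylpalladium species may be intercepted by the amine (aminocarbonylation), or closure may go 5-exo. The fallback sets out from 7 and 13 and comes back to the route at 15, which is then taken to 17. Alkyne 13 would be deprotonated with n-BuLi and formylated with DMF to give 3-[3,5-bis(benzyloxy)-4-methoxyphenyl]prop-2-ynal F1. Aryllithium 6, regenerated from iodide 7 by iodine–lithium exchange (n-BuLi, THF, −78 °C), would add to F1 to give racemic 1-[6-(benzyloxy)-3,4-dimethoxy-2-(methoxymethoxy)phenyl]-3-[3,5-bis(benzyloxy)-4-methoxyphenyl]prop-2-yn-1-ol F2. MnO2 in CH2Cl2 would oxidise F2 to the MOM-protected ynone 1-[6-(benzyloxy)-3,4-dimethoxy-2-(methoxymethoxy)phenyl]-3-[3,5-bis(benzyloxy)-4-methoxyphenyl]prop-2-yn-1-one F3. Dilute HCl in MeOH would remove the MOM group to give ynone 15, now isolated, and Et2NH in EtOH at reflux would close ring C through enaminone 16 to flavone 17.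

2. Step 4. Lithiation may be incompletely regioselective (competing removal of the hydrogen between OBn and OMe), or benzylic deprotonation of the benzyl ether may lead to Wittig rearrangement. The fallback sets out from 2 and comes back at 7, so that no benzyl ether ever meets an alkyllithium. Aldehyde 2 would be masked in the flask by LiN(Me)CH2CH2NMe2 (THF, −20 °C) as its lithium α-amino alkoxide, lithium [3,4-dimethoxy-5-(methoxymethoxy)phenyl]{[2-(dimethylamino)ethyl](methyl)amino}methanolate F4. n-BuLi would then remove the ring hydrogen between the alkoxide-bearing carbon and the OMOM group, and iodine followed by aqueous work-up would give 2-iodo-4,5-dimethoxy-3-(methoxymethoxy)benzaldehyde F5. Baeyer–Villiger oxidation with mCPBA would give 2-iodo-4,5-dimethoxy-3-(methoxymethoxy)phenyl formate F6, methanolysis (K2CO3, MeOH) would give 2-iodo-4,5-dimethoxy-3-(methoxymethoxy)phenol F7, and benzylation (BnBr, K2CO3, DMF) would give 7.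

3. Step 11. Oxygen transfer to the electron-poor C2=C3 bond may be sluggish, so that oxidation at benzylic C–H bonds or on the electron-rich rings competes. The fallback sets out from 17 and comes back at 19. LiN(i-Pr)2 in THF at −78 °C would deprotonate C3 to give the 3-lithioflavone, {5-(benzyloxy)-2-[3,5-bis(benzyloxy)-4-methoxyphenyl]-7,8-dimethoxy-4-oxo-4H-chromen-3-yl}lithium F8. B(OMe)3 would convert it into dimethyl {5-(benzyloxy)-2-[3,5-bis(benzyloxy)-4-methoxyphenyl]-7,8-dimethoxy-4-oxo-4H-chromen-3-yl}boronate F9, and oxidation of the C–B bond with H2O2 in AcOH would give flavonol 19.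

**Further compounds**

F1 | step 10 | 3-[3,5-bis(benzyloxy)-4-methoxyphenyl]prop-2-ynal | O=CC#Cc1cc(OCc2ccccc2)c(OC)c(OCc2ccccc2)c1
F2 | step 10 | 1-[6-(benzyloxy)-3,4-dimethoxy-2-(methoxymethoxy)phenyl]-3-[3,5-bis(benzyloxy)-4-methoxyphenyl]prop-2-yn-1-ol (racemic) | COCOc1c(C(O)C#Cc2cc(OCc3ccccc3)c(OC)c(OCc3ccccc3)c2)c(OCc2ccccc2)cc(OC)c1OC
F3 | step 10 | 1-[6-(benzyloxy)-3,4-dimethoxy-2-(methoxymethoxy)phenyl]-3-[3,5-bis(benzyloxy)-4-methoxyphenyl]prop-2-yn-1-one | COCOc1c(C(=O)C#Cc2cc(OCc3ccccc3)c(OC)c(OCc3ccccc3)c2)c(OCc2ccccc2)cc(OC)c1OC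
F4 | step 4 | lithium [3,4-dimethoxy-5-(methoxymethoxy)phenyl]{[2-(dimethylamino)ethyl](methyl)amino}methanolate (racemic, formed in the flask) | COCOc1cc(C(O[Li])N(C)CCN(C)C)cc(OC)c1OC
F5 | step 4 | 2-iodo-4,5-dimethoxy-3-(methoxymethoxy)benzaldehyde | COCOc1c(I)c(C=O)cc(OC)c1OC
F6 | step 4 | 2-iodo-4,5-dimethoxy-3-(methoxymethoxy)phenyl formate | COCOc1c(I)c(OC=O)cc(OC)c1OC
F7 | step 4 | 2-iodo-4,5-dimethoxy-3-(methoxymethoxy)phenol | COCOc1c(I)c(O)cc(OC)c1OC
F8 | step 11 | {5-(benzyloxy)-2-[3,5-bis(benzyloxy)-4-methoxyphenyl]-7,8-dimethoxy-4-oxo-4H-chromen-3-yl}lithium | COc1cc(OCc2ccccc2)c2c(=O)c([Li])c(-c3cc(OCc4ccccc4)c(OC)c(OCc4ccccc4)c3)oc2c1OC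
F9 | step 11 | dimethyl {5-(benzyloxy)-2-[3,5-bis(benzyloxy)-4-methoxyphenyl]-7,8-dimethoxy-4-oxo-4H-chromen-3-yl}boronate | COc1cc(OCc2ccccc2)c2c(=O)c(B(OC)OC)c(-c3cc(OCc4ccccc4)c(OC)c(OCc4ccccc4)c3)oc2c1OC
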